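**Plan**

1. Numbering used throughout: C1 ring carbinol; C2–C4 crotonoyl (C=O, CH=CH); C5 CH–O-isovaleryl; C6 lactone O–CH; C7 lactone C–CH; C8 CH2; C9 CHOH; C10 CHMe; C11/C12/C13 lactone α-carbon, C=O, methylene. Target = 1S,5S,6R,7S,9R,10S.
2. Retrosynthetic cuts: C11=C13 (E1cB loss of a C13 ester) and the C9 silyl ether; C1–C10 (α-ketol shift from an eight-membered acyloin that holds C2 in the ring); C2–C3 (propenylcerium + 1,2-dione); C1=C2 (ring-closing metathesis); O6–C12 (lactone); C5–C6 (alkoxyallylboration); C11–C13 (formaldehyde aldol); C7–C11 (Evans alkylation); C9–C10 (crotylboration).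
3. Forward order: chain C6–C10, then C11/C12, then C5/C1, γ-lactone (first ring), C13, cyclooctene (second ring), 1,2-dione, 2-hydroxy-2-propenyl ketone, contraction to the cycloheptane, unmasking of the methylene lactone and of C9–OH.
4. Stereochemistry: C9/C10 from a catalyst-controlled syn-crotylboration; C7 from an oxazolidinone auxiliary; C5/C6 from an isopinocampheylborane; C1 from C2 (addition on the face opposite the lactone, anti to the C10 methyl) by a suprafacial 1,2-shift; C11 is temporary.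

Key step: step 16

Assumption: (S)-TRIP and the (+)-α-pinene-derived (Z)-γ-alkoxyallylborane are taken to add to the Si face of the aldehyde, as they do with simple aliphatic aldehydes; the face required is stated in each step.

**Route**

Step 1
Reactants: 1 methyl 4-oxobutanoate; 2 (Z)-crotylboronic acid pinacol ester
Product: 5 (5R)-5-[(2R)-but-3-en-2-yl]oxolan-2-one, via pinacol borate 3 (not isolated), via hydroxy ester 4 (not isolated)
Conditions: (S)-TRIP [(S)-3,3'-bis(2,4,6-triisopropylphenyl)-1,1'-binaphthyl-2,2'-diyl hydrogen phosphate, 5 mol %], 4 Å MS, PhMe, −30 °C; aq. NaHCO3; then TsOH·H2O (cat.), CH2Cl2, rt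
Reagents that add atoms: none
Why: Chiral-phosphoric-acid-catalysed crotylboration through a closed chair transition state, in which the Z-boronate gives the syn C9/C10 pair and the (S)-catalyst sends the crotyl group to the Si face of the aldehyde (9R,10R as drawn); the γ-hydroxy ester then lactonises under acid.

Step 2
Reactants: 5 (5R)-5-[(2R)-but-3-en-2-yl]oxolan-2-one
Product: 8 (4R,5R)-4-[(tert-butyldimethylsilyl)oxy]-5-methylhept-6-enoic acid, via potassium hydroxy carboxylate 6 (not isolated), via bis-silyl compound 7 (not isolated)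
Conditions: KOH, MeOH/H2O, rt; evaporate; TBSCl, imidazole, DMF, rt; then K2CO3, MeOH/THF/H2O, rt; aq. citric acid
Reagents that add atoms: potassium hydroxide, [K+].[OH-]; tert-butyldimethylsilyl chloride, CC(C)(C)[Si](C)(C)Cl
Why: Saponification of the γ-lactone, exhaustive silylation and selective hydrolysis of the labile silyl ester (a standard lactone-opening sequence) should give the O-silylated acid without touching C9 or C10.

Step 3
Reactants: 8 (4R,5R)-4-[(tert-butyldimethylsilyl)oxy]-5-methylhept-6-enoic acid; 9 (R)-4-benzyl-1,3-oxazolidin-2-one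
Product: 11 (4R)-4-benzyl-3-[(4R,5R)-4-[(tert-butyldimethylsilyl)oxy]-5-methylhept-6-enoyl]-1,3-oxazolidin-2-one, via mixed pivalic anhydride 10 (not isolated)
Conditions: t-BuCOCl, Et3N, THF, −20 °C; then LiCl, 9, −20 °C → rt
Reagents that add atoms: none
Why: N-Acylation of the oxazolidinone through the mixed pivalic anhydride; no stereocentre is touched, and any minor enantiomer carried over from step 1 becomes a separable diastereomer here.

Step 4
Reactants: 11 (4R)-4-benzyl-3-[(4R,5R)-4-[(tert-butyldimethylsilyl)oxy]-5-methylhept-6-enoyl]-1,3-oxazolidin-2-one; 12 tert-butyl bromoacetate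
Product: 14 tert-butyl (3S,5R,6R)-3-[(4R)-4-benzyl-2-oxo-1,3-oxazolidine-3-carbonyl]-5-[(tert-butyldimethylsilyl)oxy]-6-methyloct-7-enoate, via sodium Z-enolate 13 (not isolated)
Conditions: NaN(SiMe3)2, THF, −78 °C; then 12, −78 → −40 °C
Reagents that add atoms: none
Why: Evans asymmetric alkylation, in which the chelated Z-sodium enolate is alkylated by the α-bromo ester on the face away from the benzyl group, setting C7 as S.

Step 5
Reactants: 14 tert-butyl (3S,5R,6R)-3-[(4R)-4-benzyl-2-oxo-1,3-oxazolidine-3-carbonyl]-5-[(tert-butyldimethylsilyl)oxy]-6-methyloct-7-enoate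
Product: 15 tert-butyl (3S,5R,6R)-5-[(tert-butyldimethylsilyl)oxy]-3-(hydroxymethyl)-6-methyloct-7-enoate
Conditions: LiBH4, MeOH (1 equiv), THF, 0 °C
Reagents that add atoms: none
Why: Reductive removal of the auxiliary, since LiBH4 reduces the activated imide carbonyl to the primary alcohol and should leave the tert-butyl ester, silyl ether and alkene intact.

Step 6
Reactants: 15 tert-butyl (3S,5R,6R)-5-[(tert-butyldimethylsilyl)oxy]-3-(hydroxymethyl)-6-methyloct-7-enoate
Product: 16 tert-butyl (3S,5R,6R)-5-[(tert-butyldimethylsilyl)oxy]-3-formyl-6-methyloct-7-enoate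
Conditions: Dess–Martin periodinane, NaHCO3, CH2Cl2, 0 °C → rt; used crude
Reagents that add atoms: none
Why: Dess–Martin oxidation under bicarbonate buffer should give the α-branched aldehyde without epimerisation at C7.

Step 7
Reactants: 16 tert-butyl (3S,5R,6R)-5-[(tert-butyldimethylsilyl)oxy]-3-formyl-6-methyloct-7-enoate; 17 allyl 4-methoxybenzyl ether
Product: 22 tert-butyl (3S,5R,6R)-5-[(tert-butyldimethylsilyl)oxy]-3-[(1R,2R)-1-hydroxy-2-[(4-methoxybenzyl)oxy]but-3-en-1-yl]-6-methyloct-7-enoate, via lithiated allyl ether 18 (not isolated), via lithium methoxyborate 19 (not isolated), via Z-alkoxyallylborane 20 (not isolated), via borinate 21 (not isolated)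
Conditions: 17, s-BuLi, THF, −78 °C; (−)-Ipc2BOMe [from (+)-α-pinene]; BF3·OEt2; then 16, −78 °C; NaOH, H2O2, 0 °C → rt
Reagents that add atoms: none
Why: Brown alkoxyallylboration, in which the Z-γ-alkoxyallylborane reacts through a chair transition state to give the syn C5/C6 diol monoether and the isopinocampheyl groups override the weak bias of the α-centre, delivering the allyl unit to the Si face (6R,5R as drawn).

Step 8
Reactants: 22 tert-butyl (3S,5R,6R)-5-[(tert-butyldimethylsilyl)oxy]-3-[(1R,2R)-1-hydroxy-2-[(4-methoxybenzyl)oxy]but-3-en-1-yl]-6-methyloct-7-enoate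
Product: 23 (4S,5R)-4-[(2R,3R)-2-[(tert-butyldimethylsilyl)oxy]-3-methylpent-4-en-1-yl]-5-[(1R)-1-[(4-methoxybenzyl)oxy]prop-2-en-1-yl]oxolan-2-one
Conditions: CSA (cat.), PhMe, 60 °C
Reagents that add atoms: none
Why: Acid-catalysed lactonisation of the γ-hydroxy tert-butyl ester (5-exo-trig acyl substitution, loss of tert-butanol) closes the lactone with C6 and C7 substituents cis, as fixed in steps 4 and 7; catalytic acid in an aprotic solvent should spare the PMB and TBS ethers.

Step 9
Reactants: 23 (4S,5R)-4-[(2R,3R)-2-[(tert-butyldimethylsilyl)oxy]-3-methylpent-4-en-1-yl]-5-[(1R)-1-[(4-methoxybenzyl)oxy]prop-2-en-1-yl]oxolan-2-one; 24 formaldehyde (from paraformaldehyde)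
Product: 26 (3R,4S,5R)-3-(hydroxymethyl) derivative of lactone 23, via lithium enolate 25 (not isolated)
Conditions: LiN(i-Pr)2, THF, −78 °C; CH2O (gas, cracked paraformaldehyde), −78 → −20 °C; aq. NH4Cl
Reagents that add atoms: none
Why: Aldol hydroxymethylation of the lactone enolate with monomeric formaldehyde, the electrophile entering anti to the C6 and C7 substituents (11R, trans); this centre is removed again in step 17.

Step 10
Reactants: 26 (3R,4S,5R)-3-(hydroxymethyl) derivative of lactone 23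
Product: 27 (3R,4S,5R)-3-(hydroxymethyl)-5-[(1R)-1-hydroxyprop-2-en-1-yl]-4-[(2R,3R)-2-[(tert-butyldimethylsilyl)oxy]-3-methylpent-4-en-1-yl]oxolan-2-one
Conditions: DDQ, CH2Cl2/pH 7 buffer, 0 °C → rt
Reagents that add atoms: none
Why: Oxidative cleavage of the PMB ether with DDQ in wet CH2Cl2 frees the C5 hydroxyl, while the TBS ether, alkenes and lactone are inert.

Step 11
Reactants: 27 (3R,4S,5R)-3-(hydroxymethyl)-5-[(1R)-1-hydroxyprop-2-en-1-yl]-4-[(2R,3R)-2-[(tert-butyldimethylsilyl)oxy]-3-methylpent-4-en-1-yl]oxolan-2-one; 28 3-methylbutanoic acid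
Product: 29 bis(3-methylbutanoate) of diol 27 (esters at C5–O and C13–O)
Conditions: 28 (2.5 equiv), DCC, DMAP (cat.), CH2Cl2, 0 °C → rt
Reagents that add atoms: none
Why: Steglich esterification acylates both hydroxyls; the C5 ester is the one in the target and the C13 ester is a latent leaving group that keeps the methylene lactone masked through the alkene and carbonyl chemistry that follows.

Step 12
Reactants: 29 bis(3-methylbutanoate) of diol 27
Product: 30 cyclooctene-fused lactone (Z-C1=C2 in the eight-membered ring C6–C7–C8–C9–C10–C2–C1–C5; C5 and C13 isovalerates; C9 OTBS)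
Conditions: (H2IMes)(PCy3)Cl2Ru=CHPh (second-generation Grubbs catalyst, 10 mol %), CH2Cl2 (1 mM), 40 °C
Reagents that add atoms: none
Why: Ring-closing metathesis of the two monosubstituted alkenes; the cis-lactone holds both chains on one face so that C1 and C2 can meet, the ring size enforces the Z-alkene, and no stereocentre is formed.

Step 13
Reactants: 30 cyclooctene-fused lactone
Product: 31 cis-1,2-diol at C1 and C2 (both hydroxyls anti to the C5 ester)
Conditions: OsO4 (5 mol %), NMO, acetone/H2O, rt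
Reagents that add atoms: osmium tetroxide, O=[Os](=O)(=O)=O; N-methylmorpholine N-oxide, C[N+]1([O-])CCOCC1; water, O
Why: Upjohn syn-dihydroxylation of the only alkene, expected anti to the allylic ester oxygen; the configuration of the two new carbinols is of no consequence because both are oxidised in step 14.

Step 14
Reactants: 31 cis-1,2-diol at C1 and C2
Product: 32 cyclooctane-1,2-dione (C1 and C2 ketones)
Conditions: IBX (2-iodoxybenzoic acid, 4 equiv), DMSO, rt; used without chromatography
Reagents that add atoms: none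
Why: IBX oxidises vicinal diols to 1,2-diones without C–C cleavage, and its neutral conditions avoid β-elimination of the C6 lactone oxygen and epimerisation at C5 or C10.

Step 15
Reactants: 32 cyclooctane-1,2-dione; 33 (E)-1-bromoprop-1-ene
Product: 36 lactone-fused (2S)-2-hydroxy-2-[(E)-prop-1-enyl]cyclooctanone (C2 carbinol next to C10 and C1 ketone next to C5), via E-propenyllithium 34 (not isolated), via propenylcerium dichloride 35 (not isolated)
Conditions: 33, t-BuLi (2 equiv), Et2O, −78 °C; CeCl3, THF, −78 °C; then 32, −78 °C; aq. NH4Cl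
Reagents that add atoms: none
Why: Organocerium 1,2-addition to a 1,2-dione: the weakly basic reagent (formed with retention from the E-bromide) adds once, at the C2 carbonyl, whose face opposite the lactone carries only the C10 hydrogen, whereas C1 is screened there by the C5 ester and on the other face by the lactone; attack anti to the C10 methyl sets the carbinol as 2S (hydroxyl on the lactone face, propenyl opposite).

Step 16
Reactants: 36 lactone-fused (2S)-2-hydroxy-2-[(E)-prop-1-enyl]cyclooctanone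
Product: 37 lactone-fused (1S)-1-[(E)-but-2-enoyl]cycloheptan-1-ol (ring C6–C7–C8–C9–C10–C1–C5; C5 and C13 isovalerates; C9 OTBS)
Conditions: Zn(OTf)2 (0.3 equiv), 4 Å MS, PhMe, 70 °C
Reagents that add atoms: none
Why: Zn(OTf)2 binds the C2 hydroxyl and the C1 carbonyl oxygen in a five-membered chelate, which holds the two oxygens syn and sets the C2–C10 bond parallel to the π* orbital of C1=O; C10 then shifts from C2 to C1 with retention while the C2 alkoxide becomes the ketone (α-ketol, or acyloin, rearrangement). The closest known reaction type is the Lewis-acid- or base-promoted ring contraction of 2-alkyl-2-hydroxycycloalkanones to 1-acylcycloalkanols. The cycloheptane arises by this 1,2-shift as a ring contraction (C1–C10 made, C2–C10 broken, C2 expelled from the ring) and not by an end-to-end cyclisation. The new centre C1 is controlled by C2: within the syn chelate C10 can reach only the face of C1 on which it already lies, so the 2S carbinol gives the 1S carbinol, with the hydroxyl on the lactone face and the acyl group opposite. The step needs migration of the ring bond in preference to the propenyl group and a favourable equilibrium; a propenyl shift merely exchanges carbinol and ketone inside the eight-membered ring and is reversible, whereas the C10 shift is pulled forward by the new enone conjugation and the loss of the cyclooctanone. The zinc chelate also disfavours ionisation of the tertiary allylic carbinol, which lies α to a carbonyl group.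

Step 17
Reactants: 37 lactone-fused (1S)-1-[(E)-but-2-enoyl]cycloheptan-1-ol
Product: 38 C9 O-TBS ether of the target (α-methylene lactone)
Conditions: DBU, CH2Cl2, 0 °C → rt
Reagents that add atoms: none
Why: E1cB elimination of the β-acyloxy group from the lactone reveals the C11=C13 methylene; the C5 ester cannot eliminate because C1 is quaternary, and the C9 silyl ether keeps that oxygen from adding to the new acceptor.

Step 18
Reactants: 38 C9 O-TBS ether of the target
Product: 39 CNP0186412.1
Conditions: HF·pyridine, pyridine/THF, 0 °C → rt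
Reagents that add atoms: none
Why: Fluoride-mediated cleavage of the secondary TBS ether under mildly acidic conditions, which should not harm the methylene lactone, the enone, the tertiary α-ketol or the ester.

**Compound list**

1 | methyl 4-oxobutanoate | COC(=O)CCC=O | starting material
2 | (Z)-crotylboronic acid pinacol ester | C/C=C\CB1OC(C)(C)C(C)(C)O1 | starting material
3 | pinacol borate of methyl (4R,5R)-4-hydroxy-5-methylhept-6-enoate | C=C[C@@H](C)[C@H](OB1OC(C)(C)C(C)(C)O1)CCC(=O)OC | intermediate (not isolated)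
4 | methyl (4R,5R)-4-hydroxy-5-methylhept-6-enoate | C=C[C@@H](C)[C@H](O)CCC(=O)OC | intermediate (not isolated)
5 | (5R)-5-[(2R)-but-3-en-2-yl]oxolan-2-one | C=C[C@@H](C)[C@H]1CCC(=O)O1 | intermediate
6 | potassium (4R,5R)-4-hydroxy-5-methylhept-6-enoate | C=C[C@@H](C)[C@H](O)CCC(=O)[O-].[K+] | intermediate (not isolated)
7 | tert-butyldimethylsilyl (4R,5R)-4-[(tert-butyldimethylsilyl)oxy]-5-methylhept-6-enoate | C=C[C@@H](C)[C@H](O[Si](C)(C)C(C)(C)C)CCC(=O)O[Si](C)(C)C(C)(C)C | intermediate (not isolated)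
8 | (4R,5R)-4-[(tert-butyldimethylsilyl)oxy]-5-methylhept-6-enoic acid | C=C[C@@H](C)[C@H](O[Si](C)(C)C(C)(C)C)CCC(=O)O | intermediate
9 | (R)-4-benzyl-1,3-oxazolidin-2-one | O=C1N[C@H](Cc2ccccc2)CO1 | starting material
10 | mixed anhydride of acid 8 with pivalic acid | C=C[C@@H](C)[C@H](O[Si](C)(C)C(C)(C)C)CCC(=O)OC(=O)C(C)(C)C | intermediate (not isolated)
11 | (4R)-4-benzyl-3-[(4R,5R)-4-[(tert-butyldimethylsilyl)oxy]-5-methylhept-6-enoyl]-1,3-oxazolidin-2-one | C=C[C@@H](C)[C@H](O[Si](C)(C)C(C)(C)C)CCC(=O)N1[C@H](Cc2ccccc2)COC1=O | intermediate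
12 | tert-butyl bromoacetate | BrCC(=O)OC(C)(C)C | starting material
13 | sodium Z-enolate of imide 11 | C=C[C@@H](C)[C@H](O[Si](C)(C)C(C)(C)C)C/C=C(\[O-])N1[C@H](Cc2ccccc2)COC1=O.[Na+] | intermediate (not isolated)
14 | tert-butyl (3S,5R,6R)-3-[(4R)-4-benzyl-2-oxo-1,3-oxazolidine-3-carbonyl]-5-[(tert-butyldimethylsilyl)oxy]-6-methyloct-7-enoate | C=C[C@@H](C)[C@H](O[Si](C)(C)C(C)(C)C)C[C@@H](CC(=O)OC(C)(C)C)C(=O)N1[C@H](Cc2ccccc2)COC1=O | intermediate
15 | tert-butyl (3S,5R,6R)-5-[(tert-butyldimethylsilyl)oxy]-3-(hydroxymethyl)-6-methyloct-7-enoate | C=C[C@@H](C)[C@H](O[Si](C)(C)C(C)(C)C)C[C@@H](CC(=O)OC(C)(C)C)CO | intermediate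
16 | tert-butyl (3S,5R,6R)-5-[(tert-butyldimethylsilyl)oxy]-3-formyl-6-methyloct-7-enoate | C=C[C@@H](C)[C@H](O[Si](C)(C)C(C)(C)C)C[C@@H](CC(=O)OC(C)(C)C)C=O | intermediate
17 | allyl 4-methoxybenzyl ether | C=CCOCc1ccc(OC)cc1 | starting material
18 | (Z)-3-[(4-methoxybenzyl)oxy]allyllithium | [Li]C/C=C\OCc1ccc(OC)cc1 | intermediate (not isolated)
19 | lithium [(Z)-3-[(4-methoxybenzyl)oxy]allyl](methoxy)bis(isopinocampheyl)borate | [Li+].CO[B-](C/C=C\OCc1ccc(OC)cc1)([C@@H]1C[C@@H]2C[C@H]([C@H]1C)C2(C)C)[C@@H]1C[C@@H]2C[C@H]([C@H]1C)C2(C)C | intermediate (not isolated)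
20 | [(Z)-3-[(4-methoxybenzyl)oxy]allyl]bis(isopinocampheyl)borane, Ipc from (+)-α-pinene | COc1ccc(CO/C=C\CB([C@@H]2C[C@@H]3C[C@H]([C@H]2C)C3(C)C)[C@@H]2C[C@@H]3C[C@H]([C@H]2C)C3(C)C)cc1 | intermediate (not isolated)
21 | O-bis(isopinocampheyl)boryl derivative of alcohol 22 | C=C[C@@H](C)[C@H](O[Si](C)(C)C(C)(C)C)C[C@@H](CC(=O)OC(C)(C)C)[C@@H](OB([C@@H]1C[C@@H]2C[C@H]([C@H]1C)C2(C)C)[C@@H]1C[C@@H]2C[C@H]([C@H]1C)C2(C)C)[C@H](OCc1ccc(OC)cc1)C=C | intermediate (not isolated)
22 | tert-butyl (3S,5R,6R)-5-[(tert-butyldimethylsilyl)oxy]-3-[(1R,2R)-1-hydroxy-2-[(4-methoxybenzyl)oxy]but-3-en-1-yl]-6-methyloct-7-enoate | C=C[C@@H](C)[C@H](O[Si](C)(C)C(C)(C)C)C[C@@H](CC(=O)OC(C)(C)C)[C@@H](O)[C@H](OCc1ccc(OC)cc1)C=C | intermediate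
23 | (4S,5R)-4-[(2R,3R)-2-[(tert-butyldimethylsilyl)oxy]-3-methylpent-4-en-1-yl]-5-[(1R)-1-[(4-methoxybenzyl)oxy]prop-2-en-1-yl]oxolan-2-one | C=C[C@@H](C)[C@H](O[Si](C)(C)C(C)(C)C)C[C@H]1CC(=O)O[C@H]1[C@H](OCc2ccc(OC)cc2)C=C | intermediate
24 | formaldehyde (used as paraformaldehyde) | C=O | starting material
25 | lithium enolate of lactone 23 | C=C[C@@H](C)[C@H](O[Si](C)(C)C(C)(C)C)C[C@H]1C=C([O-])O[C@H]1[C@H](OCc2ccc(OC)cc2)C=C.[Li+] | intermediate (not isolated)
26 | (3R,4S,5R)-3-(hydroxymethyl) derivative of lactone 23 (CH2OH trans to the C7 chain) | C=C[C@@H](C)[C@H](O[Si](C)(C)C(C)(C)C)C[C@H]1[C@H](CO)C(=O)O[C@H]1[C@H](OCc2ccc(OC)cc2)C=C | intermediate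
27 | (3R,4S,5R)-3-(hydroxymethyl)-5-[(1R)-1-hydroxyprop-2-en-1-yl]-4-[(2R,3R)-2-[(tert-butyldimethylsilyl)oxy]-3-methylpent-4-en-1-yl]oxolan-2-one | C=C[C@@H](C)[C@H](O[Si](C)(C)C(C)(C)C)C[C@H]1[C@H](CO)C(=O)O[C@H]1[C@H](O)C=C | intermediate
28 | 3-methylbutanoic acid | CC(C)CC(=O)O | starting material
29 | bis(3-methylbutanoate) of diol 27 | C=C[C@@H](C)[C@H](O[Si](C)(C)C(C)(C)C)C[C@H]1[C@H](COC(=O)CC(C)C)C(=O)O[C@H]1[C@H](OC(=O)CC(C)C)C=C | intermediate
30 | cyclooctene-fused lactone (Z-C1=C2; C5 and C13 isovalerates; C9 OTBS) | [C@@H]1(COC(=O)CC(C)C)C(=O)O[C@@H]2[C@H]1C[C@@H](O[Si](C)(C)C(C)(C)C)[C@H](C)/C=C\[C@H]2OC(=O)CC(C)C | intermediate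
31 | C1,C2-cis-diol of 30 (hydroxyls anti to the C5 ester) | [C@@H]1(COC(=O)CC(C)C)C(=O)O[C@@H]2[C@H]1C[C@@H](O[Si](C)(C)C(C)(C)C)[C@H](C)[C@H](O)[C@H](O)[C@H]2OC(=O)CC(C)C | intermediate
32 | lactone-fused cyclooctane-1,2-dione (C1, C2) | [C@@H]1(COC(=O)CC(C)C)C(=O)O[C@@H]2[C@H]1C[C@@H](O[Si](C)(C)C(C)(C)C)[C@H](C)C(=O)C(=O)[C@H]2OC(=O)CC(C)C | intermediate
33 | (E)-1-bromoprop-1-ene | C/C=C/Br | starting material
34 | (E)-prop-1-enyllithium | C/C=C/[Li] | intermediate (not isolated)
35 | dichloro[(E)-prop-1-enyl]cerium | C/C=C/[Ce](Cl)Cl | intermediate (not isolated)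
36 | lactone-fused (2S)-2-hydroxy-2-[(E)-prop-1-enyl]cyclooctanone (C2 in the ring, C1 ketone; C5 and C13 isovalerates; C9 OTBS) | [C@@H]1(COC(=O)CC(C)C)C(=O)O[C@@H]2[C@H]1C[C@@H](O[Si](C)(C)C(C)(C)C)[C@H](C)[C@@](O)(/C=C/C)C(=O)[C@H]2OC(=O)CC(C)C | intermediate
37 | lactone-fused (1S)-1-[(E)-but-2-enoyl]cycloheptan-1-ol (C5 and C13 isovalerates; C9 OTBS) | [C@@H]1(COC(=O)CC(C)C)C(=O)O[C@@H]2[C@H]1C[C@@H](O[Si](C)(C)C(C)(C)C)[C@H](C)[C@@](O)(C(=O)/C=C/C)[C@H]2OC(=O)CC(C)C | intermediate
38 | C9 O-TBS ether of the target | C=C1C(=O)O[C@@H]2[C@H]1C[C@@H](O[Si](C)(C)C(C)(C)C)[C@H](C)[C@@](O)(C(=O)/C=C/C)[C@H]2OC(=O)CC(C)C | intermediate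
39 | CNP0186412.1 | C=C1C(=O)O[C@@H]2[C@H]1C[C@@H](O)[C@H](C)[C@@](O)(C(=O)/C=C/C)[C@H]2OC(=O)CC(C)C | target

**Step count and risks**

Total: 18 steps. Longest linear sequence: 18 steps (1 → 39); compounds 2, 9, 12, 17, 24, 28 and 33 are bought.

Most likely to fail:

Step 16 (ring contraction). The Lewis acid may ionise the tertiary allylic carbinol (1,3-transposition or dehydration), or the shift may stop after propenyl migration within the eight-membered ring. The fallback sets out from dione 32 and carries an alkyne through the shift. CH3C≡CMgBr with CeCl3 (THF, −78 °C) should give the eight-membered 2-hydroxy-2-(prop-1-ynyl) ketone F1. A propargylic carbinol resists ionisation and an alkynyl group migrates poorly, so Zn(OTf)2 in toluene should move only the ring bond and give the seven-membered 1-(but-2-ynoyl) carbinol F2, still driven by ynone conjugation. Trans-selective reduction of the ynone with CrSO4 (divalent chromium) in DMF/H2O then rejoins the route at 37.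

Step 15 (mono-addition to the dione). Regio- or facial control may be lost (attack at the C1 carbonyl or on the lactone face), or the dione may enolise. The fallback sets out from diol 31 and makes the two carbons different before the carbon nucleophile arrives. Et3SiCl and imidazole at −20 °C should silylate the less hindered C1 hydroxyl (its cis neighbour on C5 is hydrogen, that of the C2 hydroxyl is the C10 methyl) to give the C1 triethylsilyl ether F3. Dess–Martin oxidation gives the C2 ketone F4, and the propenylcerium reagent 35 then meets a single carbonyl whose two α-substituents (C1–OSiEt3 and C10–Me) lie on the lactone face, which should give the 2S carbinol F5. AcOH/THF/H2O removes the triethylsilyl group in the presence of the C9 TBS ether to give the diol F6, and IBX in DMSO oxidises the secondary C1 hydroxyl, rejoining the route at 36.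

Step 12 (eight-membered ring closure). Intermolecular metathesis may outrun the strained closure, or initiation at the allylic ester alkene may be slow. The fallback sets out from diene 29 and forms the C1–C2 bond reductively instead. Ozonolysis (O3, CH2Cl2, −78 °C; PPh3) gives the dialdehyde F7, and intramolecular pinacol coupling with SmI2 (THF, t-BuOH, −78 °C, high dilution; low temperature so that ketyl coupling precedes any loss of the α-acyloxy group) should give the cis-diol as 31 and its C1,C2-bis-epimer F8. Both are oxidised by IBX as in step 14, rejoining the route at dione 32 without the alkene 30.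

**Further compounds**

F1 | step 16 | lactone-fused (2R)-2-hydroxy-2-(prop-1-ynyl)cyclooctanone (alkynyl analogue of 36) | [C@@H]1(COC(=O)CC(C)C)C(=O)O[C@@H]2[C@H]1C[C@@H](O[Si](C)(C)C(C)(C)C)[C@H](C)[C@@](O)(C#CC)C(=O)[C@H]2OC(=O)CC(C)C
F2 | step 16 | lactone-fused (1S)-1-(but-2-ynoyl)cycloheptan-1-ol (ynone analogue of 37) | [C@@H]1(COC(=O)CC(C)C)C(=O)O[C@@H]2[C@H]1C[C@@H](O[Si](C)(C)C(C)(C)C)[C@H](C)[C@@](O)(C(=O)C#CC)[C@H]2OC(=O)CC(C)C
F3 | step 15 | C1 triethylsilyl ether of diol 31 | [C@@H]1(COC(=O)CC(C)C)C(=O)O[C@@H]2[C@H]1C[C@@H](O[Si](C)(C)C(C)(C)C)[C@H](C)[C@H](O)[C@H](O[Si](CC)(CC)CC)[C@H]2OC(=O)CC(C)C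
F4 | step 15 | C2 ketone bearing the C1 triethylsilyl ether | [C@@H]1(COC(=O)CC(C)C)C(=O)O[C@@H]2[C@H]1C[C@@H](O[Si](C)(C)C(C)(C)C)[C@H](C)C(=O)[C@H](O[Si](CC)(CC)CC)[C@H]2OC(=O)CC(C)C
F5 | step 15 | (2S)-2-hydroxy-2-[(E)-prop-1-enyl] compound bearing the C1 triethylsilyl ether | [C@@H]1(COC(=O)CC(C)C)C(=O)O[C@@H]2[C@H]1C[C@@H](O[Si](C)(C)C(C)(C)C)[C@H](C)[C@@](O)(/C=C/C)[C@H](O[Si](CC)(CC)CC)[C@H]2OC(=O)CC(C)C
F6 | step 15 | C1,C2-diol with tertiary (2S) propenyl carbinol | [C@@H]1(COC(=O)CC(C)C)C(=O)O[C@@H]2[C@H]1C[C@@H](O[Si](C)(C)C(C)(C)C)[C@H](C)[C@@](O)(/C=C/C)[C@H](O)[C@H]2OC(=O)CC(C)C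
F7 | step 12 | dialdehyde from ozonolysis of 29 (formyl groups as C1 and C2) | O=C[C@@H](C)[C@H](O[Si](C)(C)C(C)(C)C)C[C@H]1[C@H](COC(=O)CC(C)C)C(=O)O[C@H]1[C@H](OC(=O)CC(C)C)C=O
F8 | step 12 | C1,C2-bis-epimer of diol 31 | [C@@H]1(COC(=O)CC(C)C)C(=O)O[C@@H]2[C@H]1C[C@@H](O[Si](C)(C)C(C)(C)C)[C@H](C)[C@@H](O)[C@@H](O)[C@H]2OC(=O)CC(C)C
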